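**Strategy**

The cyclohexa-2,5-dienone ring is cut into a four-carbon unit, C1(=O)–C6H=C5(OMe)–C4(OMe)(alkenyl), which is a 3,4-dimethoxycyclobut-2-enone already carrying the quaternary carbon, and a two-carbon unit, C2(allyl)=C3H, which is the alkyne pent-1-en-4-yne. In one operation the key step inserts this alkyne into the strained acyl C1–C4 bond of the racemic cyclobutenone under chiral zerovalent nickel catalysis: the six-membered ring is formed by two-atom ring expansion, the allyl group arrives, and the C4 stereocentre is set enantioconvergently. It exploits that C4 is quaternary (no phenol tautomer) and doubly allylic (configurationally labile on nickel). The cyclobutenone comes from methyl semisquarate and a geometrically defined alkenyllithium.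

Key step: step 5

Assumption: the sense of induction of the chiral ligand in step 5 cannot be predicted, so the ligand antipode that delivers the (4S) product is to be chosen after a first run.

**Route**

Step 1
Reactants: 1 4-iodo-1,2-dimethoxybenzene; 2 propyne
Product: 3 1,2-dimethoxy-4-(prop-1-yn-1-yl)benzene
Conditions: PdCl2(PPh3)2 (2 mol %), CuI (4 mol %), Et3N, THF, propyne (about 3 equiv, THF solution), rt, sealed flask
Reagents that add atoms: none
Why: Sonogashira coupling of an electron-rich aryl iodide with a terminal alkyne; no stereocentre is formed.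

Step 2
Reactants: 3 1,2-dimethoxy-4-(prop-1-yn-1-yl)benzene
Product: 5 4-[(1E)-2-iodoprop-1-en-1-yl]-1,2-dimethoxybenzene, via alkenylzirconocene 4 (not isolated)
Conditions: Cp2Zr(H)Cl (1.5 equiv), THF, rt to 50 °C; then I2, THF, 0 °C
Reagents that add atoms: iodine, II
Why: Schwartz hydrozirconation is a syn addition that should place zirconium on the methyl-bearing carbon, away from the aryl group (the slight excess of hydride equilibrates the regioisomers), and iodinolysis of the C–Zr bond proceeds with retention, so iodine ends trans to the aryl ring (E).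

Step 3
Reactants: 6 dimethyl squarate (3,4-dimethoxycyclobut-3-ene-1,2-dione)
Product: 8 3-methoxycyclobut-3-ene-1,2-dione (methyl semisquarate), via hydroxycyclobutenone 7 (not isolated)
Conditions: LiAlH(OtBu)3 (1.05 equiv), THF, −78 to −40 °C; aq. HCl work-up; then conc. HCl (cat.), CH2Cl2, rt
Reagents that add atoms: water, O
Why: Mono-reduction of one squarate carbonyl by the bulky hydride, then acid-catalysed allylic transposition (ionisation of the carbinol, capture of water at the distal methoxy-bearing carbon, loss of methanol) is the established semisquarate synthesis; no stereocentre remains.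

Step 4
Reactants: 5 4-[(1E)-2-iodoprop-1-en-1-yl]-1,2-dimethoxybenzene; 8 3-methoxycyclobut-3-ene-1,2-dione
Product: 11 rac-4-[(1E)-1-(3,4-dimethoxyphenyl)prop-1-en-2-yl]-3,4-dimethoxycyclobut-2-en-1-one, via alkenyllithium 9 (not isolated), via lithium alkoxide 10 (not isolated)
Conditions: 5, t-BuLi (2.0 equiv), THF/Et2O, −78 °C; cannulated into 8, THF, −78 °C; then MeOTf (1.5 equiv), −78 to 0 °C
Reagents that add atoms: methyl trifluoromethanesulfonate, COS(=O)(=O)C(F)(F)F
Why: Lithium–iodine exchange retains the alkene geometry, the alkenyllithium should add 1,2 to the more electrophilic C2 carbonyl of 8 (the C1 carbonyl is a deactivated vinylogous ester), and the tertiary lithium alkoxide is O-methylated in situ by methyl triflate; the stereocentre forms without control, and the racemate is intended.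

Step 5
Reactants: 11 rac-4-[(1E)-1-(3,4-dimethoxyphenyl)prop-1-en-2-yl]-3,4-dimethoxycyclobut-2-en-1-one; 12 pent-1-en-4-yne
Product: 13 (4S)-4-[(1E)-1-(3,4-dimethoxyphenyl)prop-1-en-2-yl]-4,5-dimethoxy-2-(prop-2-en-1-yl)cyclohexa-2,5-dien-1-one
Conditions: Ni(cod)2 (10 mol %), O,O′-(1,1′-binaphthyl-2,2′-diyl)-N,N-bis(1-phenylethyl)phosphoramidite (20 mol %; the diastereomer with the axis unlike both benzylic centres, as the enantiomer that furnishes 4S), 12 (3 equiv, syringe pump), toluene, 0 °C to rt
Reagents that add atoms: none
Why: Proposed new method: zerovalent nickel should insert into the strained acyl C1–C4 bond of 11 as in the known nickel-catalysed benzannulation of cyclobutenones with alkynes (the closest known reaction type, there racemic and ending in phenols), giving a nickelacyclopentenone/η4-vinylketene species in which C4, flanked by the C2=C3 enol ether of 11 and the side-chain alkene, is an η3-allyl terminus that exchanges faces by π–σ–π slippage, so that both enantiomers of 11 converge on the same ligand-bound intermediates. Alkyne 12 then inserts into the Ni–C4 bond with its unsubstituted terminus, and the six-membered ring is closed by acyl–alkenyl C–C reductive elimination from the resulting seven-membered nickelacycle, a formal [4+2] that expands the four-membered ring by two carbons. Because C4 is quaternary the dienone cannot tautomerise to a phenol and is released as such. The C4 stereocentre is set under catalyst control by the chiral phosphoramidite in the C4–C(alkyne) bond-forming insertion, for which enantioselective nickel- and rhodium-catalysed C–C activations of cyclobutanones with chiral phosphorus ligands are the precedent. The step needs regioselectivity, secured by sterics (the quaternary C4 can only bond to the CH terminus, leaving the allyl-bearing carbon for the acyl group), chemoselectivity over thermal 4π-opening/6π-closure onto the side-chain alkene and over alkyne oligomerisation, secured by working at 0 °C with slow addition of 12, and retention of the E-alkene, secured by the preference of the aryl group for the syn position of the allyl.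

**Compound list**

1 | 4-iodo-1,2-dimethoxybenzene | COc1ccc(I)cc1OC | starting material
2 | propyne | CC#C | starting material
3 | 1,2-dimethoxy-4-(prop-1-yn-1-yl)benzene | CC#Cc1ccc(OC)c(OC)c1 | intermediate
4 | chlorobis(cyclopentadienyl)[(1E)-1-(3,4-dimethoxyphenyl)prop-1-en-2-yl]zirconium (cyclopentadienyl rings drawn σ-bonded; zirconium trans to aryl) | C/C(=C\c1ccc(OC)c(OC)c1)[Zr](Cl)(C1C=CC=C1)C1C=CC=C1 | intermediate
5 | 4-[(1E)-2-iodoprop-1-en-1-yl]-1,2-dimethoxybenzene | C/C(I)=C\c1ccc(OC)c(OC)c1 | intermediate
6 | dimethyl squarate (3,4-dimethoxycyclobut-3-ene-1,2-dione) | COC1=C(OC)C(=O)C1=O | starting material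
7 | rac-4-hydroxy-2,3-dimethoxycyclobut-2-en-1-one | COC1=C(OC)C(O)C1=O | intermediate
8 | 3-methoxycyclobut-3-ene-1,2-dione (methyl semisquarate) | COC1=CC(=O)C1=O | intermediate
9 | [(1Z)-1-(3,4-dimethoxyphenyl)prop-1-en-2-yl]lithium (lithium trans to the aryl group) | [Li]/C(C)=C/c1ccc(OC)c(OC)c1 | intermediate
10 | rac-lithium 1-[(1E)-1-(3,4-dimethoxyphenyl)prop-1-en-2-yl]-2-methoxy-4-oxocyclobut-2-en-1-olate | [Li]OC1(/C(C)=C/c2ccc(OC)c(OC)c2)C(OC)=CC1=O | intermediate
11 | rac-4-[(1E)-1-(3,4-dimethoxyphenyl)prop-1-en-2-yl]-3,4-dimethoxycyclobut-2-en-1-one | COC1=CC(=O)C1(OC)/C(C)=C/c1ccc(OC)c(OC)c1 | intermediate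
12 | pent-1-en-4-yne | C=CCC#C | starting material
13 | (4S)-4-[(1E)-1-(3,4-dimethoxyphenyl)prop-1-en-2-yl]-4,5-dimethoxy-2-(prop-2-en-1-yl)cyclohexa-2,5-dien-1-one | C=CCC1=C[C@](OC)(/C(C)=C/c2ccc(OC)c(OC)c2)C(OC)=CC1=O | target

**Step count**

Total steps: 5. Longest linear sequence: 4 steps (1, 2, 4, 5); step 3 is a one-step side branch.

**Steps most likely to fail**

Step 5. The chiral nickel catalyst may fail to discriminate the two faces of C4, or the nickel-bound intermediates may not equilibrate, so that the racemate is simply carried through. The fallback sets out from 11 and returns at 13. Compounds 11 and 12 would be coupled under the established achiral conditions, Ni(cod)2 (10 mol %) and PPh3 (20 mol %) in toluene at 0 °C, to give rac-4-[(1E)-1-(3,4-dimethoxyphenyl)prop-1-en-2-yl]-4,5-dimethoxy-2-(prop-2-en-1-yl)cyclohexa-2,5-dien-1-one F1. The enantiomers would then be separated by preparative HPLC on an amylose tris(3,5-dimethylphenylcarbamate) phase, the (4S) fraction being 13.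

Step 2. Hydride delivery to the unsymmetrical alkyne may be insufficiently regioselective, with zirconium ending partly on the benzylic carbon and leading to the regioisomeric iodide. The fallback sets out from 3 and returns at 5. Copper-catalysed formal hydroboration of 3 (B2pin2, CuCl 5 mol %, NaOtBu, P(p-tol)3, MeOH, THF, rt) should place boron on the methyl-bearing carbon by syn borylcupration and protonation, giving 2-[(1Z)-1-(3,4-dimethoxyphenyl)prop-1-en-2-yl]-4,4,5,5-tetramethyl-1,3,2-dioxaborolane F2. Iododeboronation with retention (I2, NaOH, THF, 0 °C) should then give 5.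

Step 4. In situ O-methylation of the hindered tertiary lithium alkoxide may be slow, so that on warming the alkoxide fragments by oxy-anion-accelerated ring opening instead of being alkylated. The fallback sets out from 10 and returns at 11. The reaction would be quenched at −78 °C with aq. NH4Cl to isolate rac-4-[(1E)-1-(3,4-dimethoxyphenyl)prop-1-en-2-yl]-4-hydroxy-3-methoxycyclobut-2-en-1-one F3. This alcohol would be methylated under non-basic conditions (MeI, Ag2O, K2CO3, MeCN, rt) to give 11.

**Further compounds**

F1 | step 5 | rac-4-[(1E)-1-(3,4-dimethoxyphenyl)prop-1-en-2-yl]-4,5-dimethoxy-2-(prop-2-en-1-yl)cyclohexa-2,5-dien-1-one | C=CCC1=CC(OC)(/C(C)=C/c2ccc(OC)c(OC)c2)C(OC)=CC1=O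
F2 | step 2 | 2-[(1Z)-1-(3,4-dimethoxyphenyl)prop-1-en-2-yl]-4,4,5,5-tetramethyl-1,3,2-dioxaborolane | C/C(B1OC(C)(C)C(C)(C)O1)=C\c1ccc(OC)c(OC)c1
F3 | step 4 | rac-4-[(1E)-1-(3,4-dimethoxyphenyl)prop-1-en-2-yl]-4-hydroxy-3-methoxycyclobut-2-en-1-one | COC1=CC(=O)C1(O)/C(C)=C/c1ccc(OC)c(OC)c1
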